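**Plan**

- Retrosynthesis: the acid is unmasked from isopropyl ester 17. The dihydropyran ring of 17 is cut at two bonds at once, C2–C3 (the C–C bond at the quaternary carbinol carbon) and O1–C8a (the aryl ether bond). This gives methyl dienyl ketone 7 (C2, O1, the C2 methyl and the whole side chain) and the mixed zinc reagent 14, a (2-arylethyl)(trimethylsilylmethyl)zinc (C3, C4 and a fluoroarene).
- Ketone 7 is cut at C2'–C3' (Heck) and C4'–CH3 (carboalumination) back to dihydro-β-ionone; 14 is cut at C4–C4a (Suzuki vinylation) back to 3-bromo-4-fluorobenzoic acid.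
- Enabling feature: O1 sits on aromatic C8a, which is para to C6 carrying the carboxyl group, so a C8a–F bond is open to SNAr. C2 is a carbinol carbon bearing methyl and an alkenyl group, i.e. a masked methyl ketone. The ring atoms O1–C2–C3–C4–C4a–C8a are therefore a C=O unit plus a four-carbon unit that is nucleophilic at C3 and electrophilic at C8a.
- Forward order: side chain first (alkyne, E-vinyl iodide, E,E-dienone; cyclohexene ring bought), then the aryl piece (ester, vinylation, hydroboration/boron–zinc exchange/ligand redistribution; benzene ring bought). A one-pot asymmetric alkylation/SNAr then joins the halves and closes the dihydropyran ring, the only ring made, and saponification ends the route.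
- Stereochemistry: C2 (R) comes from catalyst-controlled Re-face alkyl transfer to ketone 7. The trisubstituted E-alkene comes from syn-carboalumination/iodinolysis and the disubstituted E-alkene from the Heck step.

Key step: step 7

Assumption: the bis(sulfonamide) diol ligand (from trans-cyclohexane-1,2-diamine and 10-camphorsulfonyl chloride, ketone reduced to the exo alcohol) is taken to induce in dienone 7 the same facial sense as in aryl and alkenyl methyl ketones, the antipode from (1S,2S)-diamine and (1R)-10-camphorsulfonyl chloride being the one expected to give Re-face delivery; should the sense prove opposite, the other antipode would be used.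

**Step 1**
Reactants: 1 dihydro-β-ionone, 4-(2,6,6-trimethylcyclohex-1-en-1-yl)butan-2-one
Product: 3 terminal alkyne 2-(but-3-yn-1-yl)-1,3,3-trimethylcyclohex-1-ene, via enol diethyl phosphate 2 (not isolated)
Conditions: LiN(iPr)2 (1.05 equiv), THF, −78 °C; ClP(O)(OEt)2, −78 °C → rt; LiN(iPr)2 (2.3 equiv), −78 °C → rt; aq. NH4Cl
Reagents that add atoms: none
Why: Kinetic deprotonation at the methyl group, O-phosphorylation and base-induced elimination of diethyl phosphate (the enol phosphate route from methyl ketones to terminal alkynes) should turn the acetyl group into the alkyne without loss of carbon.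

**Step 2**
Reactants: 3 terminal alkyne
Product: 5 vinyl iodide 2-[(3E)-4-iodo-3-methylbut-3-en-1-yl]-1,3,3-trimethylcyclohex-1-ene, via dimethyl(alkenyl)alane 4 (not isolated)
Conditions: Me3Al (2.5 equiv), Cp2ZrCl2 (0.25 equiv), CH2Cl2, 0 °C → rt; I2, THF, −30 → 0 °C
Reagents that add atoms: trimethylaluminium, C[Al](C)C; iodine, II
Why: Zirconium-catalysed syn-carboalumination of the terminal alkyne (Negishi carboalumination) should place methyl on the internal carbon and aluminium on the terminal carbon on the same side, and iodinolysis with retention should give the E-trisubstituted vinyl iodide as one geometric isomer.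

**Step 3**
Reactants: 5 vinyl iodide; 6 but-3-en-2-one (methyl vinyl ketone)
Product: 7 dienone (3E,5E)-6-methyl-8-(2,6,6-trimethylcyclohex-1-en-1-yl)octa-3,5-dien-2-one
Conditions: Pd(OAc)2 (5 mol%), K2CO3, n-Bu4NCl, DMF, rt → 40 °C
Reagents that add atoms: none
Why: In this Mizoroki–Heck reaction under phase-transfer conditions, oxidative addition of zerovalent palladium to the vinyl C–I bond with retention, syn-insertion of the enone at its CH2 terminus and syn-β-hydride elimination should give the (3E,5E)-dienone.

**Step 4**
Reactants: 8 3-bromo-4-fluorobenzoic acid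
Product: 9 propan-2-yl 3-bromo-4-fluorobenzoate
Conditions: i-PrOH (solvent), H2SO4 (cat.), reflux, molecular sieves in the return line
Reagents that add atoms: propan-2-ol, CC(C)O
Why: Fischer esterification should give the isopropyl ester, chosen because it cannot be scrambled by the isopropoxide ligands of Ti(OiPr)4 in step 7 and is removable by base at the end.

**Step 5**
Reactants: 9 propan-2-yl 3-bromo-4-fluorobenzoate; 10 2-ethenyl-4,4,5,5-tetramethyl-1,3,2-dioxaborolane
Product: 11 propan-2-yl 3-ethenyl-4-fluorobenzoate
Conditions: PdCl2(dppf) (3 mol%), K3PO4, 1,4-dioxane/H2O (9:1), 80 °C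
Reagents that add atoms: none
Why: Suzuki–Miyaura coupling should take place at the C–Br bond only, since the C–F bond is inert to zerovalent palladium and phosphate is too weak a nucleophile for SNAr.

**Step 6**
Reactants: 11 propan-2-yl 3-ethenyl-4-fluorobenzoate
Product: 14 {2-[2-fluoro-5-(propan-2-yloxycarbonyl)phenyl]ethyl}[(trimethylsilyl)methyl]zinc, via alkyl(diethyl)borane 12 (not isolated), via bis(2-arylethyl)zinc 13 (not isolated)
Conditions: Et2BH (from BH3·SMe2 and BEt3), Et2O, 0 °C → rt; evaporate; Et2Zn (neat, 2 equiv), 0 °C; BEt3 and excess Et2Zn removed in vacuo (twice); (Me3SiCH2)2Zn (1.0 equiv per dialkylzinc), toluene, rt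
Reagents that add atoms: diethylzinc, CC[Zn]CC; bis[(trimethylsilyl)methyl]zinc, C[Si](C)(C)C[Zn]C[Si](C)(C)C
Why: Anti-Markovnikov hydroboration of the vinylarene by the dialkylborane and boron–zinc exchange driven by evaporation of BEt3 should give the primary dialkylzinc 13 (two molecules of 11 per zinc) without touching the hindered aryl ester or the aryl fluoride, and ligand redistribution with (Me3SiCH2)2Zn should then give the mixed diorganozinc 14, one 2-arylethyl group per zinc, in which the trimethylsilylmethyl group acts as a non-transferable ligand.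

**Step 7**
Reactants: 7 dienone; 14 (2-arylethyl)(trimethylsilylmethyl)zinc
Product: 17 propan-2-yl (2R)-2-methyl-2-[(1E,3E)-4-methyl-6-(2,6,6-trimethylcyclohex-1-en-1-yl)hexa-1,3-dien-1-yl]-3,4-dihydro-2H-chromene-6-carboxylate, via titanium tertiary alkoxide 15 (not isolated), via potassium tertiary alkoxide 16 (not isolated)
Conditions: 14 (2 equiv), bis(sulfonamide) diol ligand (10 mol%), Ti(OiPr)4 (1.2 equiv), toluene, rt; then KN(SiMe3)2 (4 equiv), THF, 0 → 50 °C; aq. NaHCO3; Et3N-deactivated silica
Reagents that add atoms: none
Why: The chiral titanium bis(sulfonamide) diolate formed from the ligand and Ti(OiPr)4 takes the 2-arylethyl group from 14, the trimethylsilylmethyl group staying on zinc, and delivers it to the Re face of the titanium-bound carbonyl of 7, which forms the C2–C3 bond and titanium alkoxide 15; this is the catalytic asymmetric addition of organozinc reagents to ketones, known for (E)-alkenyl methyl ketones and functionalised dialkylzincs, run here with a mixed alkyl(trimethylsilylmethyl)zinc of the kind that transfers only its alkyl group in titanium-catalysed carbonyl additions. KN(SiMe3)2 then turns the titanium-bound alkoxide into potassium alkoxide 16, whose oxygen attacks the fluorine-bearing aromatic carbon to give an anionic σ-complex stabilised by the para ester, and loss of fluoride forms the O1–C8a bond, the closest known type being the base-mediated SNAr cyclisation of 3-(2-fluoroaryl)propan-1-ols to chromans. The dihydropyran ring closes in a 6-exo-trig addition–elimination mode on the arene. The C2 stereocentre is set only in the alkyl transfer, under catalyst control through methyl versus dienyl differentiation, and the ring closure leaves the C2–O bond intact, so the configuration should be carried over unchanged. The step needs 1,2- over 1,4- or 1,6-addition (secured by the hard titanium alkyl and Lewis-acid activation of the carbonyl), tolerance of the ester (organozinc reagent, ester matched to the isopropoxide ligands) and cyclisation over intermolecular attack of isopropoxide on the fluoroarene (secured by the six-membered transition state and dilution).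

**Step 8**
Reactants: 17 chroman isopropyl ester
Product: 18 (2R)-2-methyl-2-[(1E,3E)-4-methyl-6-(2,6,6-trimethylcyclohex-1-en-1-yl)hexa-1,3-dien-1-yl]-3,4-dihydro-2H-chromene-6-carboxylic acid
Conditions: KOH (5 equiv), EtOH/H2O (4:1), 60 °C; then 1 M aq. KHSO4 to pH 4–5, 0 °C, immediate extraction
Reagents that add atoms: potassium hydroxide, [K+].[OH-]
Why: Saponification by acyl–oxygen cleavage should free the acid, since the tertiary dienylic aryl ether and the diene are stable to base, and the cold, weakly acidic work-up avoids ionisation at C2.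

**Compound list**

1 | dihydro-β-ionone, 4-(2,6,6-trimethylcyclohex-1-en-1-yl)butan-2-one | CC(=O)CCC1=C(C)CCCC1(C)C | starting material
2 | diethyl 4-(2,6,6-trimethylcyclohex-1-en-1-yl)but-1-en-2-yl phosphate | C=C(CCC1=C(C)CCCC1(C)C)OP(=O)(OCC)OCC | intermediate
3 | 2-(but-3-yn-1-yl)-1,3,3-trimethylcyclohex-1-ene | C#CCCC1=C(C)CCCC1(C)C | intermediate
4 | dimethyl[(1E)-2-methyl-4-(2,6,6-trimethylcyclohex-1-en-1-yl)but-1-en-1-yl]alane | C[Al](C)/C=C(\C)CCC1=C(C)CCCC1(C)C | intermediate
5 | 2-[(3E)-4-iodo-3-methylbut-3-en-1-yl]-1,3,3-trimethylcyclohex-1-ene | I/C=C(\C)CCC1=C(C)CCCC1(C)C | intermediate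
6 | but-3-en-2-one | CC(=O)C=C | starting material
7 | (3E,5E)-6-methyl-8-(2,6,6-trimethylcyclohex-1-en-1-yl)octa-3,5-dien-2-one | CC(=O)/C=C/C=C(\C)CCC1=C(C)CCCC1(C)C | intermediate
8 | 3-bromo-4-fluorobenzoic acid | OC(=O)c1ccc(F)c(Br)c1 | starting material
9 | propan-2-yl 3-bromo-4-fluorobenzoate | CC(C)OC(=O)c1ccc(F)c(Br)c1 | intermediate
10 | 2-ethenyl-4,4,5,5-tetramethyl-1,3,2-dioxaborolane | C=CB1OC(C)(C)C(C)(C)O1 | starting material
11 | propan-2-yl 3-ethenyl-4-fluorobenzoate | CC(C)OC(=O)c1ccc(F)c(C=C)c1 | intermediate
12 | propan-2-yl 3-[2-(diethylboranyl)ethyl]-4-fluorobenzoate | CCB(CC)CCc1cc(C(=O)OC(C)C)ccc1F | intermediate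
13 | bis{2-[2-fluoro-5-(propan-2-yloxycarbonyl)phenyl]ethyl}zinc | CC(C)OC(=O)c1ccc(F)c(CC[Zn]CCc2cc(C(=O)OC(C)C)ccc2F)c1 | intermediate
14 | {2-[2-fluoro-5-(propan-2-yloxycarbonyl)phenyl]ethyl}[(trimethylsilyl)methyl]zinc | C[Si](C)(C)C[Zn]CCc1cc(C(=O)OC(C)C)ccc1F | intermediate
15 | tri(propan-2-yloxy)titanium (3R,4E,6E)-1-[2-fluoro-5-(propan-2-yloxycarbonyl)phenyl]-3,7-dimethyl-9-(2,6,6-trimethylcyclohex-1-en-1-yl)nona-4,6-dien-3-olate | CC1=C(CC/C(C)=C/C=C/[C@@](O[Ti](OC(C)C)(OC(C)C)OC(C)C)(C)CCc2cc(C(=O)OC(C)C)ccc2F)C(C)(C)CCC1 | intermediate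
16 | potassium (3R,4E,6E)-1-[2-fluoro-5-(propan-2-yloxycarbonyl)phenyl]-3,7-dimethyl-9-(2,6,6-trimethylcyclohex-1-en-1-yl)nona-4,6-dien-3-olate | CC1=C(CC/C(C)=C/C=C/[C@@]([O-])(C)CCc2cc(C(=O)OC(C)C)ccc2F)C(C)(C)CCC1.[K+] | intermediate
17 | propan-2-yl (2R)-2-methyl-2-[(1E,3E)-4-methyl-6-(2,6,6-trimethylcyclohex-1-en-1-yl)hexa-1,3-dien-1-yl]-3,4-dihydro-2H-chromene-6-carboxylate | CC1=C(CC/C(C)=C/C=C/[C@@]2(C)CCc3cc(C(=O)OC(C)C)ccc3O2)C(C)(C)CCC1 | intermediate
18 | (2R)-2-methyl-2-[(1E,3E)-4-methyl-6-(2,6,6-trimethylcyclohex-1-en-1-yl)hexa-1,3-dien-1-yl]-3,4-dihydro-2H-chromene-6-carboxylic acid | CC1=C(CC/C(C)=C/C=C/[C@@]2(C)CCc3cc(C(=O)O)ccc3O2)C(C)(C)CCC1 | target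

**Totals**

Total step count: 8. Longest linear sequence: 5 steps (steps 1, 2, 3, 7, 8, or equally steps 4, 5, 6, 7, 8).

**Steps most likely to fail**

Step 7. The alkoxide may stay bound to titanium and fail to attack the arene, isopropoxide released from titanium may etherify the fluoroarene between molecules, or facial discrimination between methyl and dienyl may be incomplete. The fallback sets out from 7 and 14 and gives up the one-pot mode: only the asymmetric alkyl transfer is run, the mixture is quenched with aqueous NH4Cl, and the tertiary alcohol propan-2-yl 4-fluoro-3-[(3R,4E,6E)-3-hydroxy-3,7-dimethyl-9-(2,6,6-trimethylcyclohex-1-en-1-yl)nona-4,6-dien-1-yl]benzoate F1 is isolated free of titanium and zinc and, if needed, enriched on a chiral stationary phase. In a separate flask F1 is cyclised with KN(SiMe3)2 in THF at 0 °C → rt by SNAr, which comes back to the route at 17.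

Step 6. The borane may add in part at the benzylic carbon, may slowly reduce the ester, or the exchange may leave ethyl groups on zinc that would then compete with the 2-arylethyl group in step 7. The fallback sets out from 11 and avoids boron–zinc exchange and ethylzinc species altogether. Hydroboration with 9-borabicyclo[3.3.1]nonane in THF should give the B-alkyl borane propan-2-yl 3-[2-(9-borabicyclo[3.3.1]nonan-9-yl)ethyl]-4-fluorobenzoate F2. Oxidation with 30% H2O2 in aqueous NaOAc at 0 °C → rt should give the primary alcohol propan-2-yl 4-fluoro-3-(2-hydroxyethyl)benzoate F3, and Appel iodination (I2, PPh3, imidazole, CH2Cl2) the iodide propan-2-yl 4-fluoro-3-(2-iodoethyl)benzoate F4. Insertion of zinc dust (activated with 1,2-dibromoethane and Me3SiCl) in THF at 40 °C should give the alkylzinc iodide {2-[2-fluoro-5-(propan-2-yloxycarbonyl)phenyl]ethyl}zinc iodide F5. Addition of Me3SiCH2Li (1.0 equiv) at −78 °C, exchange of the solvent for toluene and filtration of the lithium iodide under argon comes back to the route at 14.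

Step 3. The enone may oligomerise, the trisubstituted alkene may migrate or lose its geometry on palladium, or a second insertion may occur. The fallback sets out from 5: iodine–lithium exchange (t-BuLi, Et2O, −78 °C) and formylation with DMF should give the enal (2E)-3-methyl-5-(2,6,6-trimethylcyclohex-1-en-1-yl)pent-2-enal F6 with retained geometry. E-selective Wittig olefination with the stabilised ylide Ph3P=CHC(O)CH3 (toluene, 80 °C) comes back to the route at 7.

**Further compounds**

F1 | step 7 | propan-2-yl 4-fluoro-3-[(3R,4E,6E)-3-hydroxy-3,7-dimethyl-9-(2,6,6-trimethylcyclohex-1-en-1-yl)nona-4,6-dien-1-yl]benzoate | CC1=C(CC/C(C)=C/C=C/[C@@](O)(C)CCc2cc(C(=O)OC(C)C)ccc2F)C(C)(C)CCC1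
F2 | step 6 | propan-2-yl 3-[2-(9-borabicyclo[3.3.1]nonan-9-yl)ethyl]-4-fluorobenzoate | CC(C)OC(=O)c1ccc(F)c(CCB2C3CCCC2CCC3)c1
F3 | step 6 | propan-2-yl 4-fluoro-3-(2-hydroxyethyl)benzoate | CC(C)OC(=O)c1ccc(F)c(CCO)c1
F4 | step 6 | propan-2-yl 4-fluoro-3-(2-iodoethyl)benzoate | CC(C)OC(=O)c1ccc(F)c(CCI)c1
F5 | step 6 | {2-[2-fluoro-5-(propan-2-yloxycarbonyl)phenyl]ethyl}zinc iodide | CC(C)OC(=O)c1ccc(F)c(CC[Zn]I)c1
F6 | step 3 | (2E)-3-methyl-5-(2,6,6-trimethylcyclohex-1-en-1-yl)pent-2-enal | O=C/C=C(\C)CCC1=C(C)CCCC1(C)C
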